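11.8 % of the E charged is the level toward which this reckoning has dissolved D climbing in this flask while E stands at its charge. This is its plateau share: transfer into an empty solution divided by the sum of the first-order drains on D, namely the transfer coefficient, loss to X, and capture by charged E.

E 1.0 M; L 200 mM (held); time 15 s

1. the E.D standing at 15 s, as a percentage of the E charged
2. concentration of D in solution at 1.5 s, in percent of saturation
3. the change that raises the amount of E.D at 15 s, in percent of the E charged most ("none" if none brings more than 2 percentage points) (south-east / north-west / none)
4. amount of E.D at 15 s, in percent of the E charged, after north-west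

    L ⇌ D, rate k1*(csat - [D]) (k1 = 0.18 s⁻¹, csat = 200 mM)
    D + E.D → D.E.D (k2 = 0.31 L mol⁻¹ s⁻¹)
    D → X (k3 = 0.039 s⁻¹)
    E → G (k4 = 0.0092 s⁻¹)
    E + E.D → E.E.D (k5 = 0.086 L mol⁻¹ s⁻¹)
    E + D → E.D (k6 = 0.087 L mol⁻¹ s⁻¹)

For whoever takes over the flask: E is charged at 1.0 M against a plateau of 0.118 M of D, so this reckoning treats capture of D by E as pseudo-first-order. E decays to G far more slowly than D rises, 75 s against a rise time of 3.27 s, so this hand reckoning holds E at its charge and leaves out capture by E.D. E takes D faster than D is lost to X. By 1.5 s, D should stand at 21.7 % of saturation. E.D, made from plateau D and lost to E and D, balances at 8.36 % of the charge, so the reckoning puts y below that. Doubling the saturation doubles the plateau share, and the balance gains 4.5 percentage points. Doubling the transfer coefficient lifts the share to 14.8 %, and the balance gains 1.4 points, less than the 2 points that counts. So the transfer coefficient is left untouched and north-west is the choice.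

The forecast gives 5.6 %, 21.7 %, north-west and 9 %, reasoning that "Doubling the saturation concentration nearly doubles dissolved D".

The flask gives 5.62 % for y, 21.7 % for sat, north-west as best with 3.3 points against 1.4 points, and 8.92 % for yb, with D at 11.7 % of the charge at 15.0 s.

In the neighbouring flask, read at 4.0 s with all amounts held, the same plateau share and rise time put D at 8.33 % of the charge. That flask holds 8.31 %, with E at 95 % of its charge and E.D at 1.45 %.

(The constants used here were drawn at random within sensible limits; what happens was integrated by code.)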